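**Retrosynthetic overview**

- Feature: C2, the (R)-carbinol carbon, with its C3H2–catechol arm and the C1 carbonyl is the skeleton of (R)-3-(3,4-dihydroxyphenyl)lactic acid. Ring A without its acyl group is 2-prenylresorcinol, in which C4 and C6 are related by a mirror plane.
- Target 14 ⇐ ketone 12 by removal of three silyl ethers (fluoride) and two methoxymethyl (MOM) ethers (mild acid).
- 12 ⇐ bond from ring A C1' to the ketone carbon: aryllithium 10, from MOM-directed ortho-lithiation of symmetric arene 5, plus N-methoxy-N-methylamide 9.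
- 5 ⇐ resorcinol 1 (bis-MOM ether, lithiation at C2, prenylation). 9 ⇐ (R)-danshensu 6 (methyl ester, tris-silylation, aminolysis).
- No ring is formed; rings A and B are bought, and the single stereocentre comes from 6.

Key step: step 6

Assumption: (R)-danshensu is used as the free acid; the commercial sodium salt would serve equally in step 3 after one extra equivalent of acid.

**Step 1**
Reactants: 1 resorcinol
Product: 2 1,3-bis(methoxymethoxy)benzene
Conditions: NaH, MOMCl, DMF, 0 °C → rt
Reagents that add atoms: chloromethyl methyl ether (MOMCl), COCCl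
Why: Williamson-type O-alkylation of the bis-phenoxide by the reactive α-chloro ether should give the bis-acetal cleanly (MOM protection).

**Step 2**
Reactants: 2 1,3-bis(methoxymethoxy)benzene; 3 prenyl bromide (1-bromo-3-methylbut-2-ene)
Product: 5 1,3-bis(methoxymethoxy)-2-(3-methylbut-2-en-1-yl)benzene, via 2-lithio-1,3-bis(methoxymethoxy)benzene 4 (not isolated)
Conditions: n-BuLi, THF, 0 °C → rt; then CuI (10 mol %), 3, −78 °C → rt
Reagents that add atoms: none
Why: Directed ortho-metalation removes the most acidic ring proton, the one flanked and chelated by both MOM ethers, and the aryllithium is allylated at the primary carbon of the bromide under copper catalysis (SN2 rather than SN2').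

**Step 3**
Reactants: 6 (R)-3-(3,4-dihydroxyphenyl)lactic acid (danshensu)
Product: 7 methyl (2R)-3-(3,4-dihydroxyphenyl)-2-hydroxypropanoate
Conditions: H2SO4 (cat.), MeOH, 50 °C, argon
Reagents that add atoms: methanol, CO
Why: Fischer esterification breaks no bond at C2 and the acidic medium does not enolise the ester, so the (R) configuration should be carried through.

**Step 4**
Reactants: 7 methyl (2R)-3-(3,4-dihydroxyphenyl)-2-hydroxypropanoate
Product: 8 methyl (2R)-2-(tert-butyldimethylsilyloxy)-3-[3,4-bis(tert-butyldimethylsilyloxy)phenyl]propanoate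
Conditions: TBSCl, imidazole, DMF, rt → 40 °C
Reagents that add atoms: tert-butyldimethylsilyl chloride (TBSCl), CC(C)(C)[Si](C)(C)Cl
Why: Silylation through the silylimidazolium species (Corey protocol) should cap both phenols and the secondary alcohol under non-epimerising conditions.

**Step 5**
Reactants: 8 methyl (2R)-2-(tert-butyldimethylsilyloxy)-3-[3,4-bis(tert-butyldimethylsilyloxy)phenyl]propanoate
Product: 9 (2R)-2-(tert-butyldimethylsilyloxy)-3-[3,4-bis(tert-butyldimethylsilyloxy)phenyl]-N-methoxy-N-methylpropanamide
Conditions: MeNHOMe·HCl, i-PrMgCl, THF, −20 → 0 °C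
Reagents that add atoms: N,O-dimethylhydroxylamine hydrochloride, CNOC.Cl
Why: Aminolysis of the ester by the chloromagnesium amide made in situ (Weinreb amide formation) proceeds at low temperature, where α-silyloxy esters are known to react without loss of configuration.

**Step 6**
Reactants: 5 1,3-bis(methoxymethoxy)-2-(3-methylbut-2-en-1-yl)benzene; 9 (2R)-2-(tert-butyldimethylsilyloxy)-3-[3,4-bis(tert-butyldimethylsilyloxy)phenyl]-N-methoxy-N-methylpropanamide
Product: 12 (2R)-1-[2,4-bis(methoxymethoxy)-3-(3-methylbut-2-en-1-yl)phenyl]-2-(tert-butyldimethylsilyloxy)-3-[3,4-bis(tert-butyldimethylsilyloxy)phenyl]propan-1-one, via ring A aryllithium 10 (not isolated), via lithium hemiaminal chelate 11 (not isolated)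
Conditions: 5 (1.5 equiv), n-BuLi (1.4 equiv), TMEDA, Et2O, 0 °C → rt; then 9 (1.0 equiv), THF, −78 → −40 °C; AcOH, THF, −78 °C
Reagents that add atoms: none
Why: n-BuLi, coordinated to a MOM oxygen, removes the adjacent ring proton at C4 (identical with C6 through the mirror plane of 5) in a MOM-directed ortho-lithiation, and aryllithium 10 adds to the amide carbonyl of 9 to give the five-membered lithium chelate 11, which persists at low temperature and collapses to the ketone only on the acetic acid quench (Weinreb ketone synthesis). The closest known reaction type is the acylation of ortho-alkoxymethoxy aryllithiums by N-methoxy-N-methylamides of α-silyloxy acids. One skeletal bond, ring A C1' to the carbonyl carbon, is formed and no ring is closed. No stereocentre is created; the (R) centre from 6 should survive because the carbonyl stays masked as 11 until the base is destroyed, so no enolisable ketone meets a lithium base, and addition at −78 °C outruns removal of the α-proton of the amide. The selectivity needed is ring C–H over the benzylic, allylic CH2 of the prenyl group and a single ring site: chelation of the base by the acetal oxygens steers it kinetically to the ortho C–H, the symmetry of 5 leaves only one such site, and keeping n-BuLi below one equivalent relative to 5 leaves no butyllithium to attack the amide.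

**Step 7**
Reactants: 12 (2R)-1-[2,4-bis(methoxymethoxy)-3-(3-methylbut-2-en-1-yl)phenyl]-2-(tert-butyldimethylsilyloxy)-3-[3,4-bis(tert-butyldimethylsilyloxy)phenyl]propan-1-one
Product: 13 (2R)-1-[2,4-bis(methoxymethoxy)-3-(3-methylbut-2-en-1-yl)phenyl]-3-(3,4-dihydroxyphenyl)-2-hydroxypropan-1-one
Conditions: TBAF, AcOH (1:1), THF, 0 °C → rt, argon
Reagents that add atoms: none
Why: Fluoride-driven desilylation, buffered with acetic acid so that neither phenoxide nor enolate builds up, should cleave the two aryl silyl ethers and the activated α-keto silyl ether while the MOM acetals and the (R) centre stay untouched.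

**Step 8**
Reactants: 13 (2R)-1-[2,4-bis(methoxymethoxy)-3-(3-methylbut-2-en-1-yl)phenyl]-3-(3,4-dihydroxyphenyl)-2-hydroxypropan-1-one
Product: 14 (2R)-1-[2,4-dihydroxy-3-(3-methylbut-2-en-1-yl)phenyl]-3-(3,4-dihydroxyphenyl)-2-hydroxypropan-1-one (target)
Conditions: 3 M aq. HCl, MeOH, rt → 40 °C, stopped at full conversion
Reagents that add atoms: none
Why: Acid-catalysed acetal exchange with methanol (MOM cleavage) is fast for aryl MOM ethers, so a short, mild exposure should free both ring A phenols before the phenol can add to the prenyl double bond or the α-hydroxy ketone can enolise.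

**Compound list**

1 | resorcinol | Oc1cccc(O)c1 | starting material
2 | 1,3-bis(methoxymethoxy)benzene | COCOc1cccc(OCOC)c1 | intermediate
3 | prenyl bromide (1-bromo-3-methylbut-2-ene) | CC(C)=CCBr | starting material
4 | 2-lithio-1,3-bis(methoxymethoxy)benzene (not isolated) | [Li]c1c(OCOC)cccc1OCOC | intermediate
5 | 1,3-bis(methoxymethoxy)-2-(3-methylbut-2-en-1-yl)benzene | CC(C)=CCc1c(OCOC)cccc1OCOC | intermediate
6 | (R)-3-(3,4-dihydroxyphenyl)lactic acid (danshensu) | OC(=O)[C@H](O)Cc1ccc(O)c(O)c1 | starting material
7 | methyl (2R)-3-(3,4-dihydroxyphenyl)-2-hydroxypropanoate | COC(=O)[C@H](O)Cc1ccc(O)c(O)c1 | intermediate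
8 | methyl (2R)-2-(tert-butyldimethylsilyloxy)-3-[3,4-bis(tert-butyldimethylsilyloxy)phenyl]propanoate | COC(=O)[C@H](O[Si](C)(C)C(C)(C)C)Cc1ccc(O[Si](C)(C)C(C)(C)C)c(O[Si](C)(C)C(C)(C)C)c1 | intermediate
9 | (2R)-2-(tert-butyldimethylsilyloxy)-3-[3,4-bis(tert-butyldimethylsilyloxy)phenyl]-N-methoxy-N-methylpropanamide | CON(C)C(=O)[C@H](O[Si](C)(C)C(C)(C)C)Cc1ccc(O[Si](C)(C)C(C)(C)C)c(O[Si](C)(C)C(C)(C)C)c1 | intermediate
10 | 4-lithio-1,3-bis(methoxymethoxy)-2-(3-methylbut-2-en-1-yl)benzene (ring A aryllithium, not isolated) | CC(C)=CCc1c(OCOC)ccc([Li])c1OCOC | intermediate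
11 | lithium alkoxide of the C1 N-methoxy-N-methyl hemiaminal, (2R), C1 unassigned (chelate, not isolated) | CC(C)=CCc1c(OCOC)ccc(C(O[Li])(N(C)OC)[C@H](O[Si](C)(C)C(C)(C)C)Cc2ccc(O[Si](C)(C)C(C)(C)C)c(O[Si](C)(C)C(C)(C)C)c2)c1OCOC | intermediate
12 | (2R)-1-[2,4-bis(methoxymethoxy)-3-(3-methylbut-2-en-1-yl)phenyl]-2-(tert-butyldimethylsilyloxy)-3-[3,4-bis(tert-butyldimethylsilyloxy)phenyl]propan-1-one | CC(C)=CCc1c(OCOC)ccc(C(=O)[C@H](O[Si](C)(C)C(C)(C)C)Cc2ccc(O[Si](C)(C)C(C)(C)C)c(O[Si](C)(C)C(C)(C)C)c2)c1OCOC | intermediate
13 | (2R)-1-[2,4-bis(methoxymethoxy)-3-(3-methylbut-2-en-1-yl)phenyl]-3-(3,4-dihydroxyphenyl)-2-hydroxypropan-1-one | CC(C)=CCc1c(OCOC)ccc(C(=O)[C@H](O)Cc2ccc(O)c(O)c2)c1OCOC | intermediate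
14 | (2R)-1-[2,4-dihydroxy-3-(3-methylbut-2-en-1-yl)phenyl]-3-(3,4-dihydroxyphenyl)-2-hydroxypropan-1-one | CC(C)=CCc1c(O)ccc(C(=O)[C@H](O)Cc2ccc(O)c(O)c2)c1O | target

**Step count**

Total: 8 steps. Longest linear sequence: 6 steps (3, 4, 5, 6, 7, 8, from danshensu 6); the ring A branch (steps 1 and 2) joins at step 6.

**Steps most likely to fail**

1. Step 6. The base may remove a proton from the benzylic, allylic CH2 of the prenyl group instead of the ring proton, or the hindered aryllithium may deprotonate the amide at its α-carbon instead of adding. Fallback: the metal is fixed on the ring by halogen–lithium exchange. Setting out from 2, NBS in MeCN at 0 °C should brominate the position para to one acetal oxygen to give 1-bromo-2,4-bis(methoxymethoxy)benzene F1. Lithium diisopropylamide in THF at −78 °C, which does not exchange bromine, should remove the proton between the two MOM ethers to give 3-lithio-1-bromo-2,4-bis(methoxymethoxy)benzene F2, not isolated. CuI-catalysed allylation with 3 should then give 1-bromo-2,4-bis(methoxymethoxy)-3-(3-methylbut-2-en-1-yl)benzene F3. Bromine–lithium exchange with n-BuLi in THF at −78 °C, far faster than any deprotonation, delivers aryllithium 10, and acylation with 9 as in step 6 comes back to the route at 12.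

2. Step 8. Under the acid, the C4 phenol may add across the prenyl double bond to close a 2,2-dimethylchroman, and the α-hydroxy ketone may enolise with erosion of the (R) centre. Fallback: the MOM groups are exchanged for silyl groups before any phenol is free, so that no strong acid is needed. Setting out from 12, TMSOTf with 2,2'-bipyridyl in CH2Cl2 at 0 °C should convert the two aryl MOM ethers into aryl trimethylsilyl ethers, giving (2R)-1-[2,4-bis(trimethylsilyloxy)-3-(3-methylbut-2-en-1-yl)phenyl]-2-(tert-butyldimethylsilyloxy)-3-[3,4-bis(tert-butyldimethylsilyloxy)phenyl]propan-1-one F4. TBAF buffered with AcOH in THF would then remove all five silyl groups in one operation, coming back to the route at 14.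

3. Step 5. The magnesium base may epimerise the α-silyloxy carbon or cleave aryl silyl ethers, and aminolysis of the hindered ester may stall. Fallback: the amide is made before silylation. Setting out from 6, carbodiimide coupling (EDC·HCl, HOBt, MeNHOMe·HCl, N-methylmorpholine, DMF, 0 °C → rt) should give (2R)-3-(3,4-dihydroxyphenyl)-2-hydroxy-N-methoxy-N-methylpropanamide F5. TBSCl and imidazole in DMF would then silylate all three hydroxyl groups, coming back to the route at 9.

**Further compounds**

F1 | step 6 | 1-bromo-2,4-bis(methoxymethoxy)benzene | COCOc1ccc(Br)c(OCOC)c1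
F2 | step 6 | 3-lithio-1-bromo-2,4-bis(methoxymethoxy)benzene | [Li]c1c(OCOC)ccc(Br)c1OCOC
F3 | step 6 | 1-bromo-2,4-bis(methoxymethoxy)-3-(3-methylbut-2-en-1-yl)benzene | CC(C)=CCc1c(OCOC)ccc(Br)c1OCOC
F4 | step 8 | (2R)-1-[2,4-bis(trimethylsilyloxy)-3-(3-methylbut-2-en-1-yl)phenyl]-2-(tert-butyldimethylsilyloxy)-3-[3,4-bis(tert-butyldimethylsilyloxy)phenyl]propan-1-one | CC(C)=CCc1c(O[Si](C)(C)C)ccc(C(=O)[C@H](O[Si](C)(C)C(C)(C)C)Cc2ccc(O[Si](C)(C)C(C)(C)C)c(O[Si](C)(C)C(C)(C)C)c2)c1O[Si](C)(C)C
F5 | step 5 | (2R)-3-(3,4-dihydroxyphenyl)-2-hydroxy-N-methoxy-N-methylpropanamide | CON(C)C(=O)[C@H](O)Cc1ccc(O)c(O)c1
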